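The target is cut at the methylene bridge into a chromene phenol (ring B) and an enantiopure acylfilicinic-type trione (ring A), and the chromene is traced to an aryl 1,1-dimethylpropargyl ether. The key step exploits the fact that the pyran oxygen O1 of ring B sits on C8a, next to the isobutyryl-bearing C8: an ether placed on that chelated oxygen of a bis-MOM phlorisobutyrophenone has only one free ortho carbon, the future C4a. Cationic gold then forms the C4–C4a bond and closes the pyran in one 6-endo operation. Ring A carries the lone stereocentre, set by phase-transfer prenylation of a mixed methylmalonate.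

Key step: step 4

Assumption: the (S,S)-configured N-spiro bis(binaphthyl)ammonium bromide is taken to alkylate 16 on the face that gives (S)-18; if the first run shows the opposite sense, its (R,R)-antipode is used and nothing else changes.

Step 1
Reactants: 1 phloroglucinol; 2 isobutyryl chloride
Product: 3 2-methyl-1-(2,4,6-trihydroxyphenyl)propan-1-one
Conditions: AlCl3 (4 equiv), PhNO2, 65 °C; then ice, 1 M HCl
Reagents that add atoms: isobutyryl chloride (2), CC(C)C(Cl)=O
Why: Friedel–Crafts C-acylation of the symmetrical, very nucleophilic triphenol, in which the first acyl group deactivates the ring and so limits the reaction to monoacylation.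

Step 2
Reactants: 3 2-methyl-1-(2,4,6-trihydroxyphenyl)propan-1-one; 4 chloromethyl methyl ether
Product: 5 1-[2-hydroxy-4,6-bis(methoxymethoxy)phenyl]-2-methylpropan-1-one
Conditions: 4 (2.2 equiv), iPr2NEt (3 equiv), CH2Cl2, 0 °C → rt
Reagents that add atoms: chloromethyl methyl ether (4), COCCl
Why: Williamson-type acetal etherification in which one ortho hydroxyl stays hydrogen-bonded to the ketone and is left free when two equivalents of 4 are used, the usual behaviour of 2,4,6-trihydroxyaryl ketones; MOM ethers keep the arene electron-rich for step 4.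

Step 3
Reactants: 5 1-[2-hydroxy-4,6-bis(methoxymethoxy)phenyl]-2-methylpropan-1-one; 6 3-chloro-3-methylbut-1-yne
Product: 7 1-[2,4-bis(methoxymethoxy)-6-(2-methylbut-3-yn-2-yloxy)phenyl]-2-methylpropan-1-one
Conditions: 6 (2 equiv), CuCl2·2H2O (2 mol%), DBU (2 equiv), MeCN, 0 °C → rt
Reagents that add atoms: 3-chloro-3-methylbut-1-yne (6), CC(C)(Cl)C#C
Why: Copper-catalysed propargylic etherification, in which DBU deprotonates the chelated phenol and the copper acetylide of 6 ionises to a copper allenylidene that the phenoxide captures at the tertiary carbon, a process that tolerates hindered and hydrogen-bonded phenols.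

Step 4
Reactants: 7 1-[2,4-bis(methoxymethoxy)-6-(2-methylbut-3-yn-2-yloxy)phenyl]-2-methylpropan-1-one
Product: 8 1-[5,7-bis(methoxymethoxy)-2,2-dimethyl-2H-chromen-8-yl]-2-methylpropan-1-one
Conditions: Ph3PAuNTf2 (3 mol%), 4 Å MS, CH2Cl2, rt
Reagents that add atoms: none
Why: Ph3PAuNTf2, a source of cationic monovalent gold, binds the terminal alkyne of 7, and the arene carbon that lies between the ether oxygen and a MOM ether attacks the terminal alkyne carbon in a Friedel–Crafts manner; rearomatisation and protodeauration then release 8 and the catalyst. The closest known reaction type is the gold- or platinum-catalysed cycloisomerisation (intramolecular alkyne hydroarylation) of aryl propargyl ethers to 2H-chromenes. The pyran ring closes in the 6-endo-dig mode, the new bond being C4–C4a, and no stereocentre is formed. The step needs the pyran oxygen to be the one beside the isobutyryl group, and this is built into the substrate: the second carbon flanking the ether oxygen already carries the acyl group, and the other free arene carbon, between the two MOM ethers, cannot reach the alkyne. Endo rather than 5-exo closure is expected because the terminal alkyne carbon is the accessible one, the gem-dimethyl group compresses the tether and the attacking carbon is activated by three oxygen substituents. The MOM acetals and the tertiary propargylic C–O bond must survive, for which a non-protic catalyst in dry CH2Cl2 at room temperature is chosen.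

Step 5
Reactants: 8 1-[5,7-bis(methoxymethoxy)-2,2-dimethyl-2H-chromen-8-yl]-2-methylpropan-1-one
Product: 9 1-(5,7-dihydroxy-2,2-dimethyl-2H-chromen-8-yl)-2-methylpropan-1-one
Conditions: 3 M aq. HCl, MeOH, 45 °C
Reagents that add atoms: none
Why: Acid-catalysed acetal exchange (MOM cleavage) with methanol as the acceptor of the formaldehyde unit; the 2,2-dimethylchromene and the aryl ketone are inert to dilute methanolic HCl at this temperature.

Step 6
Reactants: 9 1-(5,7-dihydroxy-2,2-dimethyl-2H-chromen-8-yl)-2-methylpropan-1-one; 10 dimethyl(methylidene)ammonium iodide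
Product: 11 1-{6-[(dimethylamino)methyl]-5,7-dihydroxy-2,2-dimethyl-2H-chromen-8-yl}-2-methylpropan-1-one
Conditions: 10 (1.1 equiv), Et3N (1.2 equiv), CH2Cl2, 0 °C → rt
Reagents that add atoms: dimethyl(methylidene)ammonium iodide (10), C=[N+](C)C.[I-]
Why: Phenol Mannich reaction, in which C6, the only free ring carbon and flanked by two hydroxyls, attacks the preformed iminium ion at low temperature much faster than the styrene-like C3=C4 bond.

Step 7
Reactants: 12 2,2,5-trimethyl-1,3-dioxane-4,6-dione; 13 tert-butanol
Product: 14 3-tert-butoxy-2-methyl-3-oxopropanoic acid (racemic)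
Conditions: t-BuOH, reflux
Reagents that add atoms: tert-butanol (13), CC(C)(C)O
Why: Alcoholysis of the cyclic acylal, in which tert-butanol opens the dioxanedione and acetone is lost, gives the malonic half-ester below the temperature of decarboxylation.

Step 8
Reactants: 14 3-tert-butoxy-2-methyl-3-oxopropanoic acid; 15 2,2-diphenylethanol
Product: 16 1-tert-butyl 3-(2,2-diphenylethyl) 2-methylpropanedioate (racemic)
Conditions: DCC, DMAP (cat.), CH2Cl2, 0 °C → rt
Reagents that add atoms: 2,2-diphenylethanol (15), OCC(c1ccccc1)c1ccccc1
Why: Steglich esterification of the half-acid with a primary alcohol leaves the tert-butyl ester untouched and gives a malonate with two orthogonal esters, one acid-labile and one base-labile.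

Step 9
Reactants: 16 1-tert-butyl 3-(2,2-diphenylethyl) 2-methylpropanedioate; 17 1-bromo-3-methylbut-2-ene
Product: 18 1-tert-butyl 3-(2,2-diphenylethyl) (2S)-2-methyl-2-(3-methylbut-2-en-1-yl)propanedioate
Conditions: 17 (3 equiv), (S,S)-3,4,5-trifluorophenyl-NAS bromide (5 mol%), 50% aq. KOH (5 equiv), toluene, −40 °C
Reagents that add atoms: 1-bromo-3-methylbut-2-ene (17), CC(C)=CCBr
Why: Asymmetric phase-transfer enolate alkylation (SN2), in which the potassium enolate of the α-methylmalonate is paired with the C2-symmetric chiral ammonium cation, which tells the bulky tert-butyl ester from the diphenylethyl ester and shields one enolate face, so that the allylic bromide is attacked from the open face and the quaternary stereocentre should be set as (S).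

Step 10
Reactants: 18 1-tert-butyl 3-(2,2-diphenylethyl) (2S)-2-methyl-2-(3-methylbut-2-en-1-yl)propanedioate
Product: 20 (2R)-2-[(2,2-diphenylethoxy)carbonyl]-2,5-dimethylhex-4-enoic acid, via trimethylsilyl ester 19 (not isolated)
Conditions: Me3SiOTf (2 equiv), 2,6-lutidine (3 equiv), CH2Cl2, 0 °C → rt; then H2O, aq. citric acid
Reagents that add atoms: trimethylsilyl trifluoromethanesulfonate, C[Si](C)(C)OS(=O)(=O)C(F)(F)F (its Me3Si group is present in 19 only)
Why: Silyl triflate-mediated tert-butyl ester cleavage, in which O-silylation is followed by loss of the tert-butyl cation as isobutene under lutidine buffering and water then hydrolyses the silyl ester, so that the acid-sensitive prenyl alkene, the primary ester and the hydrogen-free stereocentre are not touched (the descriptor changes from S to R only because the priorities change).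

Step 11
Reactants: 20 (2R)-2-[(2,2-diphenylethoxy)carbonyl]-2,5-dimethylhex-4-enoic acid; 21 5-methylhexane-2,4-dione
Product: 23 2,2-diphenylethyl (2R)-4-acetyl-2,6-dimethyl-2-(3-methylbut-2-en-1-yl)-3,5-dioxoheptanoate, via acid chloride 22 (not isolated)
Conditions: 1-chloro-N,N,2-trimethylprop-1-en-1-amine, CH2Cl2, 0 °C → rt; then 21, MgCl2, pyridine, CH2Cl2, 0 °C → rt
Reagents that add atoms: 5-methylhexane-2,4-dione (21), CC(=O)CC(=O)C(C)C; 1-chloro-N,N,2-trimethylprop-1-en-1-amine, CC(C)=C(Cl)N(C)C (its chlorine is present in 22 only)
Why: Neutral acid chloride formation followed by soft-enolisation C-acylation of the chelated magnesium chloride enolate of the β-diketone (Claisen-type acylation); 22 has no α-hydrogen, so neither ketene formation nor racemisation is possible.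

Step 12
Reactants: 23 2,2-diphenylethyl (2R)-4-acetyl-2,6-dimethyl-2-(3-methylbut-2-en-1-yl)-3,5-dioxoheptanoate
Product: 24 (4S)-3,5-dihydroxy-4-methyl-4-(3-methylbut-2-en-1-yl)-2-(2-methylpropanoyl)cyclohexa-2,5-dien-1-one
Conditions: LiN(iPr)2 (3.3 equiv), THF, −78 → 0 °C; then cold 1 M HCl
Reagents that add atoms: none
Why: Dieckmann (intramolecular Claisen) condensation, in which the acidic methine is deprotonated first, LiN(iPr)2 then removes an acetyl CH3 proton under kinetic control, and this terminal enolate attacks the non-enolisable primary ester through a six-membered transition state (6-exo-trig), the product being held as its stabilised enolate until the quench; the stereocentre has no hydrogen and keeps all four bonds.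

Step 13
Reactants: 11 1-{6-[(dimethylamino)methyl]-5,7-dihydroxy-2,2-dimethyl-2H-chromen-8-yl}-2-methylpropan-1-one; 24 (4S)-3,5-dihydroxy-4-methyl-4-(3-methylbut-2-en-1-yl)-2-(2-methylpropanoyl)cyclohexa-2,5-dien-1-one
Product: 26 (4S)-6-{[5,7-dihydroxy-2,2-dimethyl-8-(2-methylpropanoyl)-2H-chromen-6-yl]methyl}-3,5-dihydroxy-4-methyl-4-(3-methylbut-2-en-1-yl)-2-(2-methylpropanoyl)cyclohexa-2,5-dien-1-one (CNP0301804.1), via ortho-quinone methide 25 (not isolated)
Conditions: 1,4-dioxane, 80 °C, Ar
Reagents that add atoms: none
Why: Mannich-base alkylation, in which the ammonium enolate formed from 11 and the acidic trione 24 loses dimethylamine on warming to give quinone methide 25, C6 of 24 (its only nucleophilic carbon) adds to 25 in a Michael reaction, and tautomerisation restores the aromatic ring; the quaternary stereocentre is not involved and the moderate temperature avoids sigmatropic loss of the prenyl group.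

Compound list
1 | phloroglucinol (benzene-1,3,5-triol) | Oc1cc(O)cc(O)c1 | starting material
2 | isobutyryl chloride | CC(C)C(Cl)=O | starting material
3 | 2-methyl-1-(2,4,6-trihydroxyphenyl)propan-1-one | CC(C)C(=O)c1c(O)cc(O)cc1O | intermediate
4 | chloromethyl methyl ether | COCCl | starting material
5 | 1-[2-hydroxy-4,6-bis(methoxymethoxy)phenyl]-2-methylpropan-1-one | CC(C)C(=O)c1c(O)cc(OCOC)cc1OCOC | intermediate
6 | 3-chloro-3-methylbut-1-yne | CC(C)(Cl)C#C | starting material
7 | 1-[2,4-bis(methoxymethoxy)-6-(2-methylbut-3-yn-2-yloxy)phenyl]-2-methylpropan-1-one | CC(C)C(=O)c1c(OCOC)cc(OCOC)cc1OC(C)(C)C#C | intermediate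
8 | 1-[5,7-bis(methoxymethoxy)-2,2-dimethyl-2H-chromen-8-yl]-2-methylpropan-1-one | CC(C)C(=O)c1c(OCOC)cc(OCOC)c2C=CC(C)(C)Oc12 | intermediate
9 | 1-(5,7-dihydroxy-2,2-dimethyl-2H-chromen-8-yl)-2-methylpropan-1-one | CC(C)C(=O)c1c(O)cc(O)c2C=CC(C)(C)Oc12 | intermediate
10 | dimethyl(methylidene)ammonium iodide | C=[N+](C)C.[I-] | starting material
11 | 1-{6-[(dimethylamino)methyl]-5,7-dihydroxy-2,2-dimethyl-2H-chromen-8-yl}-2-methylpropan-1-one | CC(C)C(=O)c1c(O)c(CN(C)C)c(O)c2C=CC(C)(C)Oc12 | intermediate
12 | 2,2,5-trimethyl-1,3-dioxane-4,6-dione | CC1C(=O)OC(C)(C)OC1=O | starting material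
13 | tert-butanol | CC(C)(C)O | starting material
14 | 3-tert-butoxy-2-methyl-3-oxopropanoic acid (racemic) | CC(C(=O)O)C(=O)OC(C)(C)C | intermediate
15 | 2,2-diphenylethanol | OCC(c1ccccc1)c1ccccc1 | starting material
16 | 1-tert-butyl 3-(2,2-diphenylethyl) 2-methylpropanedioate (racemic) | CC(C(=O)OC(C)(C)C)C(=O)OCC(c1ccccc1)c1ccccc1 | intermediate
17 | 1-bromo-3-methylbut-2-ene (prenyl bromide) | CC(C)=CCBr | starting material
18 | 1-tert-butyl 3-(2,2-diphenylethyl) (2S)-2-methyl-2-(3-methylbut-2-en-1-yl)propanedioate | CC(C)=CC[C@@](C(=O)OC(C)(C)C)(C)C(=O)OCC(c1ccccc1)c1ccccc1 | intermediate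
19 | 1-(2,2-diphenylethyl) 3-(trimethylsilyl) (2S)-2-methyl-2-(3-methylbut-2-en-1-yl)propanedioate | CC(C)=CC[C@@](C(=O)O[Si](C)(C)C)(C)C(=O)OCC(c1ccccc1)c1ccccc1 | intermediate (not isolated)
20 | (2R)-2-[(2,2-diphenylethoxy)carbonyl]-2,5-dimethylhex-4-enoic acid | CC(C)=CC[C@@](C(=O)O)(C)C(=O)OCC(c1ccccc1)c1ccccc1 | intermediate
21 | 5-methylhexane-2,4-dione | CC(=O)CC(=O)C(C)C | starting material
22 | 2,2-diphenylethyl (2S)-2-(chlorocarbonyl)-2,5-dimethylhex-4-enoate | CC(C)=CC[C@@](C(Cl)=O)(C)C(=O)OCC(c1ccccc1)c1ccccc1 | intermediate (not isolated)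
23 | 2,2-diphenylethyl (2R)-4-acetyl-2,6-dimethyl-2-(3-methylbut-2-en-1-yl)-3,5-dioxoheptanoate | CC(C)=CC[C@@](C(=O)C(C(C)=O)C(=O)C(C)C)(C)C(=O)OCC(c1ccccc1)c1ccccc1 | intermediate
24 | (4S)-3,5-dihydroxy-4-methyl-4-(3-methylbut-2-en-1-yl)-2-(2-methylpropanoyl)cyclohexa-2,5-dien-1-one | CC(C)=CC[C@@]1(C)C(O)=CC(=O)C(C(=O)C(C)C)=C1O | intermediate
25 | 5-hydroxy-2,2-dimethyl-6-methylidene-8-(2-methylpropanoyl)-2H-chromen-7(6H)-one | CC(C)C(=O)C1=C2OC(C)(C)C=CC2=C(O)C(=C)C1=O | intermediate (not isolated)
26 | (4S)-6-{[5,7-dihydroxy-2,2-dimethyl-8-(2-methylpropanoyl)-2H-chromen-6-yl]methyl}-3,5-dihydroxy-4-methyl-4-(3-methylbut-2-en-1-yl)-2-(2-methylpropanoyl)cyclohexa-2,5-dien-1-one | CC(C)=CC[C@@]1(C)C(O)=C(Cc2c(O)c3c(c(C(=O)C(C)C)c2O)OC(C)(C)C=C3)C(=O)C(C(=O)C(C)C)=C1O | target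

Total step count: 13.
Longest linear sequence: 7 steps (steps 7–12 followed by step 13; the chromene branch, steps 1–6 followed by step 13, is equally long).

Steps most likely to fail

1. Step 4 (gold-catalysed ring closure). The Lewis-acidic gold centre may ionise the tertiary propargylic C–O bond, or adventitious acid may cleave a MOM acetal, before the arene has attacked the alkyne, so that the side chain is lost and not cyclised. Fallback: the pyran ring is built through a different bond set, starting from phenol 5, which still has the chelated hydroxyl free. Heating 5 with 3-methylbut-2-enal and catalytic ethylenediammonium diacetate in toluene should lead, by aldol-type attack of the carbon between the free hydroxyl and the neighbouring MOM ether and loss of water, to the dienone 3,5-bis(methoxymethoxy)-6-(3-methylbut-2-en-1-ylidene)-2-(2-methylpropanoyl)cyclohexa-2,4-dien-1-one F1. Oxa-6π electrocyclisation of F1 closes the ring with the same oxygen in the pyran; the sequence rejoins the route at 8 and bypasses 7.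

2. Step 13 (methylene-bridge formation). Retro-Mannich and amine exchange may pass the CH2 unit between the partners, so that symmetrical bis-chromenyl and bis-trione methanes grow at the expense of 26, or the quinone methide may be captured through an enol oxygen instead of carbon. Fallback: the polarity of the partners is reversed, starting from 24 and 9. Trione 24 is aminomethylated at C6 with dimethyl(methylidene)ammonium iodide and Et3N to give (4S)-6-[(dimethylamino)methyl]-3,5-dihydroxy-4-methyl-4-(3-methylbut-2-en-1-yl)-2-(2-methylpropanoyl)cyclohexa-2,5-dien-1-one F2. Warming F2 with a slight excess of 9 in MeCN should release dimethylamine and the strongly electrophilic (6R)-5-hydroxy-6-methyl-6-(3-methylbut-2-en-1-yl)-2-methylidene-4-(2-methylpropanoyl)cyclohex-4-ene-1,3-dione F3. The electron-rich C6 of 9 adds to F3 in the conjugate Friedel–Crafts manner known for 2-alkylidene-1,3-diones and acylphloroglucinols, which returns to the route at 26.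

3. Step 11 (C-acylation of the diketone). The hindered acid chloride may acylate the enol oxygen instead of the central carbon of 21, or the crowded triacylmethane may lose an acyl group by retro-Claisen cleavage during work-up. Fallback: the order of C–C bond formation is changed, starting from 20 (through 22). Acid chloride 22 is added to the kinetic lithium enolate of 3-methylbutan-2-one (2 equiv, THF, −78 °C), a Claisen-type ketone acylation that should give 2,2-diphenylethyl (2R)-2,6-dimethyl-2-(3-methylbut-2-en-1-yl)-3,5-dioxoheptanoate F4. The central carbon of F4 is then acetylated with the small electrophile acetyl chloride (MgCl2, pyridine, CH2Cl2), which comes back to the route at 23.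

Further compounds
F1 | step 4 | 3,5-bis(methoxymethoxy)-6-(3-methylbut-2-en-1-ylidene)-2-(2-methylpropanoyl)cyclohexa-2,4-dien-1-one | CC(C)C(=O)C1=C(OCOC)C=C(OCOC)C(=CC=C(C)C)C1=O
F2 | step 13 | (4S)-6-[(dimethylamino)methyl]-3,5-dihydroxy-4-methyl-4-(3-methylbut-2-en-1-yl)-2-(2-methylpropanoyl)cyclohexa-2,5-dien-1-one | CC(C)=CC[C@@]1(C)C(O)=C(CN(C)C)C(=O)C(C(=O)C(C)C)=C1O
F3 | step 13 | (6R)-5-hydroxy-6-methyl-6-(3-methylbut-2-en-1-yl)-2-methylidene-4-(2-methylpropanoyl)cyclohex-4-ene-1,3-dione | CC(C)=CC[C@@]1(C)C(=O)C(=C)C(=O)C(C(=O)C(C)C)=C1O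
F4 | step 11 | 2,2-diphenylethyl (2R)-2,6-dimethyl-2-(3-methylbut-2-en-1-yl)-3,5-dioxoheptanoate | CC(C)=CC[C@@](C(=O)CC(=O)C(C)C)(C)C(=O)OCC(c1ccccc1)c1ccccc1
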